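The flavanone is cut in ring C at O1–C2 and C3–C4. O1–C8a–C4a–C4 of phloroglucinol ring A becomes the heterodiene of a 4-methoxy ortho-quinone methide. C2=C3 becomes the vinyl group of a ring B styrene that already carries the luteolin unit at C5'. One catalytic asymmetric inverse-demand hetero-[4+2] step joins the halves, closes ring C and sets C2 through a sacrificial C4 centre, without base. It exploits O4', para to the vinyl-bearing C1', which stabilises charge at C2. Since O4' sits between O3' and the C8'' aryl group, the ring B catechol is locked as a diphenylmethylene ketal so that its lone pair stays conjugated; all other phenols are benzyl ethers.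

Key step: step 11

Assumption: the C5'–C8'' biaryl axis is flanked by only three oxygen substituents and is undefined in the target as drawn. It is taken as configurationally labile, so C2 is the only stereo-element to control.

Remark: the sense of induction of the chiral acid cannot be predicted safely. The catalyst antipode is fixed in a trial with a simple 4-alkoxystyrene carried through to a flavanone of known configuration.

Locants: unprimed = flavanone rings A and C; primed = flavanone ring B; double-primed = flavone core; triple-primed = flavone ring B. LutBn4-8-yl = 5,7-bis(benzyloxy)-2-[3,4-bis(benzyloxy)phenyl]-4-oxo-4H-chromen-8-yl.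

Step 1
Reactants: 1 2,4,6-trihydroxyacetophenone (phloroacetophenone)
Product: 2 1-[4,6-bis(benzyloxy)-2-hydroxyphenyl]ethanone
Conditions: BnBr (2.0 equiv), K2CO3 (2.2 equiv), DMF, rt to 50 °C
Reagents that add atoms: benzyl bromide, BrCc1ccccc1
Why: Williamson etherification in which the phenol hydrogen-bonded to the acetyl carbonyl is the least nucleophilic, so two equivalents of benzyl bromide should stop at the 4,6-diether.

Step 2
Reactants: 2 1-[4,6-bis(benzyloxy)-2-hydroxyphenyl]ethanone
Product: 3 1-[4,6-bis(benzyloxy)-2-hydroxy-3-iodophenyl]ethanone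
Conditions: NIS (1.0 equiv), TFA (cat.), MeCN, 0 °C to rt
Reagents that add atoms: N-iodosuccinimide, O=C1CCC(=O)N1I
Why: Electrophilic aromatic iodination at C3, the activated site ortho to the free phenol and flanked by only one benzyloxy group, which is the usual position of monohalogenation in 2-hydroxy-4,6-dialkoxyacetophenones and becomes C8'' of the flavone.

Step 3
Reactants: 3 1-[4,6-bis(benzyloxy)-2-hydroxy-3-iodophenyl]ethanone; 4 3,4-bis(benzyloxy)benzaldehyde
Product: 5 (E)-1-[4,6-bis(benzyloxy)-2-hydroxy-3-iodophenyl]-3-[3,4-bis(benzyloxy)phenyl]prop-2-en-1-one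
Conditions: KOH (50 % aq.), EtOH/THF, rt; then dilute HCl
Reagents that add atoms: none
Why: Claisen–Schmidt condensation of the methyl ketone enolate with a non-enolisable aldehyde, where E1cB loss of water gives the favoured E-enone and no second aldehyde is yet present to compete.

Step 4
Reactants: 5 the (E)-2'-hydroxy-3'-iodochalcone
Product: 6 5,7-bis(benzyloxy)-2-[3,4-bis(benzyloxy)phenyl]-8-iodo-4H-chromen-4-one (8-iodo-tetra-O-benzylluteolin)
Conditions: I2 (10 mol %), DMSO, 120 °C
Reagents that add atoms: none
Why: Iodine–DMSO oxidative cyclisation of a 2'-hydroxychalcone (oxa-Michael closure by the only free phenol, alpha-iodination, loss of HI, DMSO as terminal oxidant), which places the iodine-bearing carbon next to O1'' as C8''.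

Step 5
Reactants: 7 5-bromovanillin
Product: 8 3-bromo-4,5-dihydroxybenzaldehyde
Conditions: AlCl3 (1.2 equiv), pyridine (4.4 equiv), CH2Cl2, reflux; then aq. HCl
Reagents that add atoms: none
Why: Chelation-assisted Lewis acid ether cleavage in which aluminium bound to the neighbouring phenolate activates only the ortho OMe group toward nucleophilic demethylation, while aldehyde and aryl bromide stay inert.

Step 6
Reactants: 8 3-bromo-4,5-dihydroxybenzaldehyde
Product: 9 7-bromo-2,2-diphenyl-1,3-benzodioxole-5-carbaldehyde
Conditions: Ph2CCl2 (1.3 equiv), K2CO3 (3 equiv), MeCN, 60 °C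
Reagents that add atoms: dichlorodiphenylmethane, ClC(Cl)(c1ccccc1)c1ccccc1
Why: Catechol ketalisation with a gem-dichloride (two SN1-type substitutions), giving a base-stable, hydrogenolysable dioxole whose five-membered ring keeps the O4' lone pair aligned with the ring B pi system even after an aryl group is placed ortho to it.

Step 7
Reactants: 9 7-bromo-2,2-diphenyl-1,3-benzodioxole-5-carbaldehyde
Product: 10 2,2-diphenyl-7-(4,4,5,5-tetramethyl-1,3,2-dioxaborolan-2-yl)-1,3-benzodioxole-5-carbaldehyde
Conditions: B2pin2 (1.2 equiv), Pd(dppf)Cl2 (3 mol %), KOAc (3 equiv), 1,4-dioxane, 90 °C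
Reagents that add atoms: bis(pinacolato)diboron, CC1(C)OB(OC1(C)C)B1OC(C)(C)C(C)(C)O1
Why: Miyaura borylation (oxidative addition of the aryl bromide to zerovalent palladium, acetate-assisted transmetalation), a reaction that tolerates aldehydes and ketals.

Step 8
Reactants: 6 8-iodo-tetra-O-benzylluteolin; 10 the ring B pinacol boronate
Product: 11 7-(LutBn4-8-yl)-2,2-diphenyl-1,3-benzodioxole-5-carbaldehyde
Conditions: Pd(OAc)2 (5 mol %), SPhos (10 mol %), K3PO4 (3 equiv), toluene/H2O 10:1, 90 °C
Reagents that add atoms: none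
Why: Suzuki–Miyaura coupling forming the C5'–C8'' bond with a bulky electron-rich biarylphosphine suited to tri-ortho-substituted biaryls, placed after flavone formation so that the ring B aldehyde never meets an aldol step.

Step 9
Reactants: 11 the flavone-bearing ring B aldehyde
Product: 12 8-(6-ethenyl-2,2-diphenyl-1,3-benzodioxol-4-yl)-5,7-bis(benzyloxy)-2-[3,4-bis(benzyloxy)phenyl]-4H-chromen-4-one (flavone-bearing ring B styrene)
Conditions: MePPh3Br (1.3 equiv), KOtBu (1.2 equiv), THF, 0 °C
Reagents that add atoms: methyltriphenylphosphonium bromide, C[P+](c1ccccc1)(c1ccccc1)c1ccccc1.[Br-]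
Why: Wittig methylenation, in which the non-stabilised ylide reacts far faster with the aryl aldehyde than with the vinylogous-ester carbonyl of the flavone.

Step 10
Reactants: 13 2,4,6-trihydroxybenzaldehyde
Product: 14 4,6-bis(benzyloxy)-2-hydroxybenzaldehyde
Conditions: BnBr (2.0 equiv), K2CO3 (2.2 equiv), DMF, rt
Reagents that add atoms: benzyl bromide, BrCc1ccccc1
Why: Williamson etherification that leaves free the one phenol chelated to the formyl group, which is the oxygen that later becomes O1.

Step 11
Reactants: 12 flavone-bearing ring B styrene; 14 4,6-bis(benzyloxy)-2-hydroxybenzaldehyde; 15 trimethyl orthoformate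
Product: 18 (2S,4S)-cis-5,7-bis(benzyloxy)-4-methoxyflavan whose ring B is the 3',4'-O-diphenylmethylene ketal carrying LutBn4-8-yl at C5', via dimethyl acetal 16 (not isolated), via ortho-quinone methide 17 (not isolated)
Conditions: 14 (1.5 equiv, slow addition), 15 (3 equiv), chiral IDPi Brønsted acid (BINOL-derived imidodiphosphorimidate, P=NSO2CF3 groups, 3,3'-aryl = 3,5-(CF3)2C6H3; 10 mol %), 5 Å MS, CH2Cl2/toluene, −40 °C; Et3N quench at −40 °C; chromatographic removal of the 2,4-trans isomer
Reagents that add atoms: trimethyl orthoformate 15, COC(OC)OC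
Why: Proposed new method: the acid first exchanges the aldehyde of 14 with 15 to give acetal 16, then expels methanol to give 17 as its O-protonated oxocarbenium form paired with the chiral IDPi anion, and the CH2 terminus of styrene 12 attacks the methide carbon (C3–C4 bond) while positive charge builds at C2, onto which the ring A oxygen O1 collapses (O1–C2 bond). The closest known reaction types are the achiral Lewis acid three-component chroman synthesis from salicylaldehydes, orthoformates and styrenes and the chiral Brønsted acid [4+2] cycloadditions of ortho-quinone methides generated in situ; the intermolecular enantioselective version with an unfunctionalised vinylarene has not been shown. Ring C closes as a six-membered ring in a highly asynchronous inverse-demand hetero-[4+2] mode, four atoms (O1, C8a, C4a, C4) coming from 17 and two (C3, C2) from 12. C4 is controlled by the confined counter-anion, which shields one face of the planar cation, and C2 is controlled by C4 through an endo, half-chair closure that places aryl and OMe both pseudo-equatorial, so that (4S) is relayed to (2S) in the 2,4-cis product. Regioselectivity needs the cation at C2 and is secured by O4' para to C1', held in conjugation by the dioxole ring; chemoselectivity for the vinyl group over arene C–H sites is helped by the electron-poor flavone core and by slow addition of 14, and the very easily ionised trioxygenated acetal should still react although the basic flavone carbonyl levels the acid strength. Because a 2,4-trans isomer formed from the same C4 face has the opposite C2 configuration, it is removed before C4 is erased, and the cold amine quench guards against acid-induced scrambling at C4 or C2.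

Step 12
Reactants: 18 the (2S,4S)-4-methoxyflavan
Product: 19 (2S)-flavan-4-ol with the same protecting groups (mixture of C4 epimers)
Conditions: PPTS (0.2 equiv), THF/H2O 4:1, rt to 40 °C
Reagents that add atoms: water, O
Why: Acid-catalysed SN1 solvolysis in which the C4 cation, stabilised by two ortho oxygens (O1, O5) and one para oxygen (O7) of ring A, forms under conditions too mild for the O1–C2 bond, the ketal or the benzyl ethers and is trapped by excess water, the C4 configuration being irrelevant from here on.

Step 13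
Reactants: 19 the (2S)-flavan-4-ol
Product: 20 (2S)-5,7-bis(benzyloxy)flavanone whose ring B is the 3',4'-O-diphenylmethylene ketal carrying LutBn4-8-yl at C5'
Conditions: Dess–Martin periodinane (1.3 equiv), NaHCO3 (solid, 5 equiv), CH2Cl2, 0 °C to rt
Reagents that add atoms: none
Why: Dess–Martin oxidation of a secondary benzylic alcohol under buffered, essentially neutral conditions, which converges both C4 epimers on one ketone and offers no base that could open ring C by retro-oxa-Michael reaction.

Step 14
Reactants: 20 the protected (2S)-flavanone–flavone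
Product: 21 CNP0224656.1, (2S)-eriodictyol linked through C5' to C8'' of luteolin
Conditions: H2 (1 atm), 10 % Pd/C, THF/MeOH 1:1, AcOH (trace), rt; base-free work-up
Reagents that add atoms: none
Why: Heterogeneous hydrogenolysis of six O-benzyl ethers and of the doubly benzylic diphenylmethylene ketal under neutral to faintly acidic conditions, which should leave the conjugated C2''=C3'' bond, both carbonyl groups and the base-labile C2 stereocentre untouched.

Compound list
1 | 2,4,6-trihydroxyacetophenone | CC(=O)c1c(O)cc(O)cc1O | starting material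
2 | 1-[4,6-bis(benzyloxy)-2-hydroxyphenyl]ethanone | CC(=O)c1c(O)cc(OCc2ccccc2)cc1OCc1ccccc1 | intermediate
3 | 1-[4,6-bis(benzyloxy)-2-hydroxy-3-iodophenyl]ethanone | Ic1c(O)c(C(C)=O)c(OCc2ccccc2)cc1OCc1ccccc1 | intermediate
4 | 3,4-bis(benzyloxy)benzaldehyde | O=Cc1ccc(OCc2ccccc2)c(OCc2ccccc2)c1 | starting material
5 | (E)-1-[4,6-bis(benzyloxy)-2-hydroxy-3-iodophenyl]-3-[3,4-bis(benzyloxy)phenyl]prop-2-en-1-one | Ic1c(O)c(C(=O)/C=C/c2ccc(OCc3ccccc3)c(OCc3ccccc3)c2)c(OCc2ccccc2)cc1OCc1ccccc1 | intermediate
6 | 5,7-bis(benzyloxy)-2-[3,4-bis(benzyloxy)phenyl]-8-iodo-4H-chromen-4-one | Ic1c(OCc2ccccc2)cc(OCc2ccccc2)c2c(=O)cc(-c3ccc(OCc4ccccc4)c(OCc4ccccc4)c3)oc12 | intermediate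
7 | 5-bromovanillin | COc1cc(C=O)cc(Br)c1O | starting material
8 | 3-bromo-4,5-dihydroxybenzaldehyde | O=Cc1cc(O)c(O)c(Br)c1 | intermediate
9 | 7-bromo-2,2-diphenyl-1,3-benzodioxole-5-carbaldehyde | O=Cc1cc(Br)c2OC(c3ccccc3)(c3ccccc3)Oc2c1 | intermediate
10 | 2,2-diphenyl-7-(4,4,5,5-tetramethyl-1,3,2-dioxaborolan-2-yl)-1,3-benzodioxole-5-carbaldehyde | O=Cc1cc(B2OC(C)(C)C(C)(C)O2)c2OC(c3ccccc3)(c3ccccc3)Oc2c1 | intermediate
11 | 7-(LutBn4-8-yl)-2,2-diphenyl-1,3-benzodioxole-5-carbaldehyde | O=Cc1cc(-c2c(OCc3ccccc3)cc(OCc3ccccc3)c3c(=O)cc(-c4ccc(OCc5ccccc5)c(OCc5ccccc5)c4)oc23)c2OC(c3ccccc3)(c3ccccc3)Oc2c1 | intermediate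
12 | 8-(6-ethenyl-2,2-diphenyl-1,3-benzodioxol-4-yl)-5,7-bis(benzyloxy)-2-[3,4-bis(benzyloxy)phenyl]-4H-chromen-4-one | C=Cc1cc(-c2c(OCc3ccccc3)cc(OCc3ccccc3)c3c(=O)cc(-c4ccc(OCc5ccccc5)c(OCc5ccccc5)c4)oc23)c2OC(c3ccccc3)(c3ccccc3)Oc2c1 | intermediate
13 | 2,4,6-trihydroxybenzaldehyde | O=Cc1c(O)cc(O)cc1O | starting material
14 | 4,6-bis(benzyloxy)-2-hydroxybenzaldehyde | O=Cc1c(O)cc(OCc2ccccc2)cc1OCc1ccccc1 | intermediate
15 | trimethyl orthoformate | COC(OC)OC | starting material
16 | 3,5-bis(benzyloxy)-2-(dimethoxymethyl)phenol | COC(OC)c1c(O)cc(OCc2ccccc2)cc1OCc1ccccc1 | intermediate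
17 | 3,5-bis(benzyloxy)-6-(methoxymethylidene)cyclohexa-2,4-dien-1-one (drawn neutral, C=C geometry left open; present as the ion pair of its O-protonated form) | COC=C1C(=O)C=C(OCc2ccccc2)C=C1OCc1ccccc1 | intermediate
18 | (2S,4S)-cis-5,7-bis(benzyloxy)-4-methoxy-2-[7-(LutBn4-8-yl)-2,2-diphenyl-1,3-benzodioxol-5-yl]chroman | CO[C@H]1C[C@@H](c2cc(-c3c(OCc4ccccc4)cc(OCc4ccccc4)c4c(=O)cc(-c5ccc(OCc6ccccc6)c(OCc6ccccc6)c5)oc34)c3OC(c4ccccc4)(c4ccccc4)Oc3c2)Oc2cc(OCc3ccccc3)cc(OCc3ccccc3)c21 | intermediate
19 | (2S)-5,7-bis(benzyloxy)-2-[7-(LutBn4-8-yl)-2,2-diphenyl-1,3-benzodioxol-5-yl]chroman-4-ol, C4 epimers | OC1C[C@@H](c2cc(-c3c(OCc4ccccc4)cc(OCc4ccccc4)c4c(=O)cc(-c5ccc(OCc6ccccc6)c(OCc6ccccc6)c5)oc34)c3OC(c4ccccc4)(c4ccccc4)Oc3c2)Oc2cc(OCc3ccccc3)cc(OCc3ccccc3)c21 | intermediate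
20 | (2S)-5,7-bis(benzyloxy)-2-[7-(LutBn4-8-yl)-2,2-diphenyl-1,3-benzodioxol-5-yl]chroman-4-one | O=C1C[C@@H](c2cc(-c3c(OCc4ccccc4)cc(OCc4ccccc4)c4c(=O)cc(-c5ccc(OCc6ccccc6)c(OCc6ccccc6)c5)oc34)c3OC(c4ccccc4)(c4ccccc4)Oc3c2)Oc2cc(OCc3ccccc3)cc(OCc3ccccc3)c21 | intermediate
21 | CNP0224656.1, (2S)-5,7,3',4'-tetrahydroxyflavanone joined at C5' to C8'' of 5'',7'',3''',4'''-tetrahydroxyflavone | O=C1C[C@@H](c2cc(O)c(O)c(-c3c(O)cc(O)c4c(=O)cc(-c5ccc(O)c(O)c5)oc34)c2)Oc2cc(O)cc(O)c21 | target

Total step count: 14. Longest linear sequence: 10 (steps 1, 2, 3, 4, 8, 9, 11, 12, 13, 14).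

Steps most likely to fail

1. Step 11.
- The large styrene may not enter the confined pocket, which would give poor facial selectivity at C4.
- The peri 5-benzyloxy group may weaken the pseudo-equatorial preference of the methoxy group and lower the cis selectivity that relays C4 to C2.
- The basic flavone carbonyl may slow ionisation by levelling the acid.
- Cationic oligomerisation of the styrene, Friedel–Crafts self-condensation of the ring A component, or reversible ionisation at C4 or C2 may consume material or erode optical purity.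
- Fallback (known chemistry only): it sets out from aldehyde 11 and acetophenone 2 and comes back at 20. Claisen–Schmidt condensation (KOH, EtOH/THF, rt) should give the 2'-hydroxychalcone F1. Oxa-Michael cyclisation (NaOAc, EtOH, reflux) should give the racemic flavanone F2. Kinetic resolution by asymmetric transfer hydrogenation (RuCl(TsDPEN)(p-cymene), HCO2H/Et3N, EtOAc, rt) follows, using the catalyst antipode that reduces the (2R)-ketone faster. It should leave (2S)-20 unreacted and turn its enantiomer into the (2R,4R)-cis-flavan-4-ol F3, which is separated by chromatography.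

2. Step 12.
- The C4 cation may lose a proton from C3 instead of taking up water.
- It may alkylate an electron-rich arene of a second molecule.
- Prolonged acid contact may open the O1–C2 bond with loss of optical purity, or start to cleave the ketal.
- Fallback: it sets out from 18 and comes back at 20, bypassing 19, and replaces solvolysis by oxidation. DDQ (1.3 equiv) in CH2Cl2/pH 7 phosphate buffer at 0 °C should abstract hydride from the C4–H bond. That bond is activated by the methoxy group and the trioxygenated ring A, as in the oxidative cleavage of electron-rich benzylic ethers. Water then displaces methanol at the oxidised carbon to give the ketone directly. Phenol benzyl ethers are inert to DDQ at this temperature, and attack at C4 rather than C2 is the established site preference in benzylated flavans.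

3. Step 4.
- At 120 °C the HI released may strip the peri 5''-O-benzyl group.
- It may also reverse the aryl iodination before DMSO re-oxidises it.
- Fallback: it sets out from 3 and comes back at 6 by a Baker–Venkataraman sequence that needs no oxidant. Esterification of 3 with commercial 3,4-bis(benzyloxy)benzoic acid (EDC, DMAP, CH2Cl2, rt) should give the aryl ester F4. Base-induced O-to-C acyl migration (KOH, pyridine, 50 °C) should give the 1,3-diketone F5. Cyclodehydration (TsOH cat., toluene, 80 °C) should then close the pyranone ring to 6.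

Further compounds
F1 | step 11 | (E)-1-[4,6-bis(benzyloxy)-2-hydroxyphenyl]-3-[7-(LutBn4-8-yl)-2,2-diphenyl-1,3-benzodioxol-5-yl]prop-2-en-1-one | O=C(/C=C/c1cc(-c2c(OCc3ccccc3)cc(OCc3ccccc3)c3c(=O)cc(-c4ccc(OCc5ccccc5)c(OCc5ccccc5)c4)oc23)c2OC(c3ccccc3)(c3ccccc3)Oc2c1)c1c(O)cc(OCc2ccccc2)cc1OCc1ccccc1
F2 | step 11 | racemic 5,7-bis(benzyloxy)-2-[7-(LutBn4-8-yl)-2,2-diphenyl-1,3-benzodioxol-5-yl]chroman-4-one | O=C1CC(c2cc(-c3c(OCc4ccccc4)cc(OCc4ccccc4)c4c(=O)cc(-c5ccc(OCc6ccccc6)c(OCc6ccccc6)c5)oc34)c3OC(c4ccccc4)(c4ccccc4)Oc3c2)Oc2cc(OCc3ccccc3)cc(OCc3ccccc3)c21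
F3 | step 11 | (2R,4R)-cis-5,7-bis(benzyloxy)-2-[7-(LutBn4-8-yl)-2,2-diphenyl-1,3-benzodioxol-5-yl]chroman-4-ol | O[C@@H]1C[C@H](c2cc(-c3c(OCc4ccccc4)cc(OCc4ccccc4)c4c(=O)cc(-c5ccc(OCc6ccccc6)c(OCc6ccccc6)c5)oc34)c3OC(c4ccccc4)(c4ccccc4)Oc3c2)Oc2cc(OCc3ccccc3)cc(OCc3ccccc3)c21
F0 | step 12 | none | none
F4 | step 4 | 2-acetyl-3,5-bis(benzyloxy)-6-iodophenyl 3,4-bis(benzyloxy)benzoate | Ic1c(OC(=O)c2ccc(OCc3ccccc3)c(OCc3ccccc3)c2)c(C(C)=O)c(OCc2ccccc2)cc1OCc1ccccc1
F5 | step 4 | 1-[4,6-bis(benzyloxy)-2-hydroxy-3-iodophenyl]-3-[3,4-bis(benzyloxy)phenyl]propane-1,3-dione | Ic1c(O)c(C(=O)CC(=O)c2ccc(OCc3ccccc3)c(OCc3ccccc3)c2)c(OCc2ccccc2)cc1OCc1ccccc1
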